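**Plan**

1. Retrosynthetic cuts: the five O-benzyl bonds; then, in the 4-hydroxyphenyl unit, C4''–C4a'' (ring C''), O1''–C8a'' and C2''–C3''; then, in the 4-methoxyphenyl unit, C4–C4a (ring C), O1–C8a and C2–C3. What remains is a succinate (C4–C3–C3''–C4''), two benzaldehydes and two equivalents of a 3,5-bis(benzyloxy)phenyl donor (an aryltrifluoroborate).
2. Forward order: succinate imide → anti-aldol (C2–C3) → copper-catalysed O-arylation (O1–C8a) → Friedel–Crafts closure of ring C → side-chain imide → syn-aldol (C2''–C3'') → copper-catalysed O-arylation (O1''–C8a'') → Friedel–Crafts closure of ring C'' → hydrogenolysis.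
3. Enabling feature: ring A'' is a phloroglucinol ring in which C4a'' is ortho to O1'' and O5'' and para to O7'', and the acyl carbon C4'' is held five atoms away through O1''–C2''–C3''. This arene is nucleophilic enough to close the six-membered ring C'' under cold, base-free acid.
4. Stereochemistry: (S)-4-benzyl-1,3-oxazolidin-2-one steers both aldols (MgCl2 anti-aldol sets C2 S and C3 R; boron syn-aldol sets C2'' S and C3'' S). Both aryl ethers are made at oxygen, with no substitution at carbon, so anti becomes 2,3-trans and syn becomes 2'',3''-cis.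
5. Ring C'' is closed last and under acid because C3'' of the cis unit, α to the new ketone, is the less stable epimer and should not meet base as a ketone.

Key step: step 12

Remark: flavanone numbering is used; unprimed locants belong to the 4-methoxyphenyl unit (rings A and C), doubly primed locants to the 4-hydroxyphenyl unit (rings A'' and C''). Compounds 1, 3, 4, 7 and 18 are taken as commercial, as is the 3,5-bis(benzyloxy)phenol named in two fallbacks.

**Route**

Step 1
Reactants: 1 3,5-bis(benzyloxy)phenylboronic acid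
Product: 2 potassium trifluoro[3,5-bis(benzyloxy)phenyl]borate
Conditions: KHF2 (3 equiv, aq), MeOH, 0 °C → rt; recrystallise from acetone/Et2O
Reagents that add atoms: potassium hydrogen difluoride, [K+].[F-].F
Why: Treatment of an arylboronic acid with aqueous KHF2 is the standard route to the potassium aryltrifluoroborate, an air-stable, monomeric aryl donor that should transfer its aryl group to copper more cleanly than the free acid, and no stereocentre is involved.

Step 2
Reactants: 3 4-tert-butoxy-4-oxobutanoic acid; 4 (S)-4-benzyl-1,3-oxazolidin-2-one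
Product: 6 tert-butyl 4-[(4S)-4-benzyl-2-oxo-1,3-oxazolidin-3-yl]-4-oxobutanoate, via mixed pivalic anhydride 5 (not isolated)
Conditions: PivCl, Et3N, THF, −20 °C; then 4, LiCl, −20 °C → rt
Reagents that add atoms: none
Why: N-Acylation of the oxazolidinone through the mixed pivalic anhydride (LiCl and Et3N make the oxazolidinone nucleophilic enough without butyllithium) should give the imide by attack at the less hindered succinyl carbonyl, with no stereocentre formed.

Step 3
Reactants: 6 tert-butyl 4-[(4S)-4-benzyl-2-oxo-1,3-oxazolidin-3-yl]-4-oxobutanoate; 7 4-methoxybenzaldehyde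
Product: 9 tert-butyl (3R,4S)-3-{[(4S)-4-benzyl-2-oxo-1,3-oxazolidin-3-yl]carbonyl}-4-hydroxy-4-(4-methoxyphenyl)butanoate, via silyl ether 8 (not isolated)
Conditions: MgCl2 (0.2 equiv), Et3N, TMSCl, EtOAc, rt; then PPTS (cat.), MeOH, 0 °C
Reagents that add atoms: none
Why: The MgCl2-catalysed direct anti-aldol reaction of N-acyloxazolidinones (soft enolisation, silylation of the magnesium aldolate) should give the anti adduct, the chelated Z-enolate being attacked on the face away from the benzyl group so that the later C3 is R and the carbinol carbon (later C2) is S, while the tert-butyl ester resists γ-lactonisation by the new hydroxyl.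

Step 4
Reactants: 9 anti-aldol adduct (3R,4S); 2 potassium trifluoro[3,5-bis(benzyloxy)phenyl]borate
Product: 10 tert-butyl (3R,4S)-3-{[(4S)-4-benzyl-2-oxo-1,3-oxazolidin-3-yl]carbonyl}-4-[3,5-bis(benzyloxy)phenoxy]-4-(4-methoxyphenyl)butanoate
Conditions: 2 (2 equiv), Cu(OAc)2·H2O (10 mol%), DMAP (20 mol%), 4 Å molecular sieves, O2 (1 atm), CH2Cl2, rt
Reagents that add atoms: none
Why: Copper-catalysed oxidative coupling of a potassium aryltrifluoroborate with an aliphatic alcohol (Chan–Lam-type etherification: aryl transfer from boron to divalent copper, binding of the alcohol, oxidation to trivalent copper and C–O reductive elimination) should give the 3,5-bis(benzyloxy)phenyl ether with retention, because the bond is made at oxygen and the p-methoxybenzylic C–O bond is never broken, while the neutral, fluoride-free conditions spare the β-hydroxy imide and the tert-butyl ester.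

Step 5
Reactants: 10 aryl ether imide (3R,4S)
Product: 12 (2R,3S)-3-[3,5-bis(benzyloxy)phenoxy]-2-(2-tert-butoxy-2-oxoethyl)-3-(4-methoxyphenyl)propanoic acid, via peroxy acid 11 (not isolated)
Conditions: LiOH (1.5 equiv), H2O2 (4 equiv), THF/H2O 3:1, 0 °C; then Na2SO3 (aq); then 1 M HCl to pH 3, 0 °C
Reagents that add atoms: hydrogen peroxide, OO
Why: Hydroperoxide cleaves N-acyloxazolidinones at the exocyclic carbonyl even when hindered, and its low basicity should spare the tert-butyl ester and avoid β-elimination of the aryloxy group, sulfite then reducing the peroxy acid to the acid while the auxiliary is recovered.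

Step 6
Reactants: 12 (2R,3S)-3-aryloxy acid
Product: 14 tert-butyl 2-[(2S,3R)-5,7-bis(benzyloxy)-2-(4-methoxyphenyl)-4-oxochroman-3-yl]acetate, via mixed trifluoroacetic anhydride 13 (not isolated)
Conditions: TFAA (1.2 equiv), CH2Cl2, −20 → 0 °C
Reagents that add atoms: none
Why: Intramolecular Friedel–Crafts acylation through the mixed trifluoroacetic anhydride should close ring C at the phloroglucinol carbon ortho to the ether oxygen (six-membered closure, both ortho sites equivalent), turning the anti acid into the 2,3-trans flavanone, which is also the thermodynamically preferred arrangement.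

Step 7
Reactants: 14 flavanone tert-butyl ester
Product: 15 2-[(2S,3R)-5,7-bis(benzyloxy)-2-(4-methoxyphenyl)-4-oxochroman-3-yl]acetic acid
Conditions: TFA/CH2Cl2 (1:4), 0 °C → rt
Reagents that add atoms: none
Why: Acidolysis of the tert-butyl ester with loss of 2-methylpropene should leave the benzyl ethers and the cyclic, ketone-conjugated benzylic ether of the flavanone untouched.

Step 8
Reactants: 15 flavanone acetic acid; 4 (S)-4-benzyl-1,3-oxazolidin-2-one
Product: 17 (4S)-4-benzyl-3-{[(2S,3R)-5,7-bis(benzyloxy)-2-(4-methoxyphenyl)-4-oxochroman-3-yl]acetyl}-1,3-oxazolidin-2-one, via mixed pivalic anhydride 16 (not isolated)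
Conditions: PivCl, Et3N, THF, −20 °C; then 4, LiCl, −20 °C → rt
Reagents that add atoms: none
Why: Mixed-anhydride N-acylation as in step 2 should install the same (S)-auxiliary on the side chain under weakly basic conditions at low temperature, at which the hindered C3–H of the ketone is not enolised.

Step 9
Reactants: 17 side-chain imide; 18 4-(benzyloxy)benzaldehyde
Product: 21 (4S)-4-benzyl-3-{(2S,3S)-3-[4-(benzyloxy)phenyl]-2-[(2S,3R)-5,7-bis(benzyloxy)-2-(4-methoxyphenyl)-4-oxochroman-3-yl]-3-hydroxypropanoyl}-1,3-oxazolidin-2-one, via boron enolate 19 (not isolated), via boron aldolate 20 (not isolated)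
Conditions: Bu2BOTf (1.2 equiv), i-Pr2NEt (1.4 equiv), CH2Cl2, −78 → 0 °C; then 18, −78 → 0 °C; then pH 7 buffer, MeOH, H2O2, 0 °C
Reagents that add atoms: none
Why: The boron-mediated syn-aldol reaction of N-acyloxazolidinones (Z-enolate, closed chair transition state, aldehyde on the enolate face away from the benzyl group with the imide dipoles opposed) should set C3'' as S and the carbinol carbon C2'' as S under auxiliary control, the unhindered imide CH2 being enolised far faster than the tertiary C3–H of the electron-rich aryl ketone.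

Step 10
Reactants: 21 syn-aldol adduct; 2 potassium trifluoro[3,5-bis(benzyloxy)phenyl]borate
Product: 22 (4S)-4-benzyl-3-{(2S,3S)-3-[3,5-bis(benzyloxy)phenoxy]-3-[4-(benzyloxy)phenyl]-2-[(2S,3R)-5,7-bis(benzyloxy)-2-(4-methoxyphenyl)-4-oxochroman-3-yl]propanoyl}-1,3-oxazolidin-2-one
Conditions: 2 (3 equiv, in portions), Cu(OAc)2·H2O (20 mol%), DMAP (40 mol%), 4 Å molecular sieves, O2 (1 atm), CH2Cl2, rt
Reagents that add atoms: none
Why: The same copper-catalysed oxidative etherification as in step 4 should arylate the hindered benzylic hydroxyl with retention at C2'', so that the syn relation of the aldol adduct is carried unchanged into the aryl ether, DMAP being too weak a base to enolise the flavanone ketone or to start a retro-aldol cleavage.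

Step 11
Reactants: 22 aryl ether imide
Product: 24 (2S,3S)-3-[3,5-bis(benzyloxy)phenoxy]-3-[4-(benzyloxy)phenyl]-2-[(2S,3R)-5,7-bis(benzyloxy)-2-(4-methoxyphenyl)-4-oxochroman-3-yl]propanoic acid, via peroxy acid 23 (not isolated)
Conditions: LiOH (1.5 equiv), H2O2 (4 equiv), THF/H2O 3:1, 0 °C; then Na2SO3 (aq); then 1 M HCl to pH 3, 0 °C
Reagents that add atoms: hydrogen peroxide, OO
Why: Exocyclic imide cleavage by LiOOH at 0 °C with only a small excess of LiOH should free the acid and the auxiliary without enolising the flavanone ketone or eliminating the β-aryloxy group.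

Step 12
Reactants: 24 (2S,3S)-3-aryloxy acid
Product: 26 (2S,3R,2''S,3''S)-5,5'',7,7''-tetrakis(benzyloxy)-2''-[4-(benzyloxy)phenyl]-2-(4-methoxyphenyl)-[3,3''-bichromane]-4,4''-dione, via mixed trifluoroacetic anhydride 25 (not isolated)
Conditions: TFAA (1.2 equiv), CH2Cl2, −20 → 0 °C
Reagents that add atoms: none
Why: TFAA converts the acid into the mixed anhydride 25, whose acylium-like carbon C4'' is attacked by C4a'' of ring A'' (ortho to O1'' and O5'', para to O7''), and loss of the proton restores the arene; this is an intramolecular Friedel–Crafts acylation, the classical cyclodehydration of 3-aryloxypropanoic acids to chroman-4-ones. Ring C'' closes in a six-membered mode (6-exo-trig at the acyl carbon, electrophilic aromatic substitution at the ring carbon), the two ortho carbons of the symmetrical 3,5-bis(benzyloxy)phenyl group being equivalent. No new stereocentre is formed: the 2'',3''-cis relation is the syn relation of the aldol adduct of step 9, transcribed because neither the C2''–O bond nor the C3''–H bond is broken. The step needs site selectivity (ring A'' through a six-membered ring, not C8 of the already acylated ring A through a seven-membered ring, and no trifluoroacetylation of ring A''), which the tether length, the higher nucleophilicity of the unacylated phloroglucinol ring and the small excess of TFAA should secure. It also needs integrity at C3'' (the less stable epimer, α to the new ketone) and at the p-alkoxybenzylic C2''–O bond, which base-free, cold, weakly acidic conditions should secure, since the very electron-rich ring should cyclise faster than the ether ionises or the ketone enolises.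

Step 13
Reactants: 26 pentabenzyl biflavanone
Product: 27 (2S,3R,2''S,3''S)-5,5'',7,7''-tetrahydroxy-2''-(4-hydroxyphenyl)-2-(4-methoxyphenyl)-[3,3''-bichromane]-4,4''-dione
Conditions: H2 (1 atm), 10% Pd/C, EtOAc/MeOH, rt
Reagents that add atoms: none
Why: Hydrogenolysis of the five benzyl ethers over Pd/C under neutral conditions should free the five phenols without touching the methyl ether, the ketones or the base-sensitive cis C3'' centre.

**Compound list**

1 | 3,5-bis(benzyloxy)phenylboronic acid | OB(O)c1cc(OCc2ccccc2)cc(OCc2ccccc2)c1 | starting material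
2 | potassium trifluoro[3,5-bis(benzyloxy)phenyl]borate | [K+].F[B-](F)(F)c1cc(OCc2ccccc2)cc(OCc2ccccc2)c1 | intermediate
3 | 4-tert-butoxy-4-oxobutanoic acid (mono-tert-butyl succinate) | CC(C)(C)OC(=O)CCC(=O)O | starting material
4 | (S)-4-benzyl-1,3-oxazolidin-2-one | O=C1OC[C@H](Cc2ccccc2)N1 | starting material
5 | mixed anhydride of 3 with pivalic acid | CC(C)(C)OC(=O)CCC(=O)OC(=O)C(C)(C)C | intermediate
6 | tert-butyl 4-[(4S)-4-benzyl-2-oxo-1,3-oxazolidin-3-yl]-4-oxobutanoate | CC(C)(C)OC(=O)CCC(=O)N1C(=O)OC[C@@H]1Cc1ccccc1 | intermediate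
7 | 4-methoxybenzaldehyde | COc1ccc(C=O)cc1 | starting material
8 | tert-butyl (3R,4S)-3-{[(4S)-4-benzyl-2-oxo-1,3-oxazolidin-3-yl]carbonyl}-4-(4-methoxyphenyl)-4-[(trimethylsilyl)oxy]butanoate | COc1ccc(cc1)[C@@H](O[Si](C)(C)C)[C@@H](CC(=O)OC(C)(C)C)C(=O)N1C(=O)OC[C@@H]1Cc1ccccc1 | intermediate
9 | tert-butyl (3R,4S)-3-{[(4S)-4-benzyl-2-oxo-1,3-oxazolidin-3-yl]carbonyl}-4-hydroxy-4-(4-methoxyphenyl)butanoate | COc1ccc(cc1)[C@@H](O)[C@@H](CC(=O)OC(C)(C)C)C(=O)N1C(=O)OC[C@@H]1Cc1ccccc1 | intermediate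
10 | tert-butyl (3R,4S)-3-{[(4S)-4-benzyl-2-oxo-1,3-oxazolidin-3-yl]carbonyl}-4-[3,5-bis(benzyloxy)phenoxy]-4-(4-methoxyphenyl)butanoate | COc1ccc(cc1)[C@@H](Oc1cc(OCc2ccccc2)cc(OCc2ccccc2)c1)[C@@H](CC(=O)OC(C)(C)C)C(=O)N1C(=O)OC[C@@H]1Cc1ccccc1 | intermediate
11 | (2R,3S)-3-[3,5-bis(benzyloxy)phenoxy]-2-(2-tert-butoxy-2-oxoethyl)-3-(4-methoxyphenyl)propaneperoxoic acid | COc1ccc(cc1)[C@@H](Oc1cc(OCc2ccccc2)cc(OCc2ccccc2)c1)[C@@H](CC(=O)OC(C)(C)C)C(=O)OO | intermediate
12 | (2R,3S)-3-[3,5-bis(benzyloxy)phenoxy]-2-(2-tert-butoxy-2-oxoethyl)-3-(4-methoxyphenyl)propanoic acid | COc1ccc(cc1)[C@@H](Oc1cc(OCc2ccccc2)cc(OCc2ccccc2)c1)[C@@H](CC(=O)OC(C)(C)C)C(=O)O | intermediate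
13 | mixed anhydride of 12 with trifluoroacetic acid | COc1ccc(cc1)[C@@H](Oc1cc(OCc2ccccc2)cc(OCc2ccccc2)c1)[C@@H](CC(=O)OC(C)(C)C)C(=O)OC(=O)C(F)(F)F | intermediate
14 | tert-butyl 2-[(2S,3R)-5,7-bis(benzyloxy)-2-(4-methoxyphenyl)-4-oxochroman-3-yl]acetate | COc1ccc([C@H]2Oc3cc(OCc4ccccc4)cc(OCc4ccccc4)c3C(=O)[C@@H]2CC(=O)OC(C)(C)C)cc1 | intermediate
15 | 2-[(2S,3R)-5,7-bis(benzyloxy)-2-(4-methoxyphenyl)-4-oxochroman-3-yl]acetic acid | COc1ccc([C@H]2Oc3cc(OCc4ccccc4)cc(OCc4ccccc4)c3C(=O)[C@@H]2CC(=O)O)cc1 | intermediate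
16 | mixed anhydride of 15 with pivalic acid | COc1ccc([C@H]2Oc3cc(OCc4ccccc4)cc(OCc4ccccc4)c3C(=O)[C@@H]2CC(=O)OC(=O)C(C)(C)C)cc1 | intermediate
17 | (4S)-4-benzyl-3-{[(2S,3R)-5,7-bis(benzyloxy)-2-(4-methoxyphenyl)-4-oxochroman-3-yl]acetyl}-1,3-oxazolidin-2-one | COc1ccc([C@H]2Oc3cc(OCc4ccccc4)cc(OCc4ccccc4)c3C(=O)[C@@H]2CC(=O)N2C(=O)OC[C@@H]2Cc2ccccc2)cc1 | intermediate
18 | 4-(benzyloxy)benzaldehyde | O=Cc1ccc(OCc2ccccc2)cc1 | starting material
19 | (Z)-dibutylboron enolate of 17 | CCCCB(CCCC)O/C(=C\[C@@H]1[C@@H](c2ccc(OC)cc2)Oc2cc(OCc3ccccc3)cc(OCc3ccccc3)c2C1=O)N1C(=O)OC[C@@H]1Cc1ccccc1 | intermediate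
20 | O-dibutylboryl aldolate of 21 | COc1ccc([C@H]2Oc3cc(OCc4ccccc4)cc(OCc4ccccc4)c3C(=O)[C@@H]2[C@H](C(=O)N2C(=O)OC[C@@H]2Cc2ccccc2)[C@H](OB(CCCC)CCCC)c2ccc(OCc3ccccc3)cc2)cc1 | intermediate
21 | (4S)-4-benzyl-3-{(2S,3S)-3-[4-(benzyloxy)phenyl]-2-[(2S,3R)-5,7-bis(benzyloxy)-2-(4-methoxyphenyl)-4-oxochroman-3-yl]-3-hydroxypropanoyl}-1,3-oxazolidin-2-one | COc1ccc([C@H]2Oc3cc(OCc4ccccc4)cc(OCc4ccccc4)c3C(=O)[C@@H]2[C@H](C(=O)N2C(=O)OC[C@@H]2Cc2ccccc2)[C@H](O)c2ccc(OCc3ccccc3)cc2)cc1 | intermediate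
22 | (4S)-4-benzyl-3-{(2S,3S)-3-[3,5-bis(benzyloxy)phenoxy]-3-[4-(benzyloxy)phenyl]-2-[(2S,3R)-5,7-bis(benzyloxy)-2-(4-methoxyphenyl)-4-oxochroman-3-yl]propanoyl}-1,3-oxazolidin-2-one | COc1ccc([C@H]2Oc3cc(OCc4ccccc4)cc(OCc4ccccc4)c3C(=O)[C@@H]2[C@H](C(=O)N2C(=O)OC[C@@H]2Cc2ccccc2)[C@H](Oc2cc(OCc3ccccc3)cc(OCc3ccccc3)c2)c2ccc(OCc3ccccc3)cc2)cc1 | intermediate
23 | peroxy acid corresponding to 24 | COc1ccc([C@H]2Oc3cc(OCc4ccccc4)cc(OCc4ccccc4)c3C(=O)[C@@H]2[C@H](C(=O)OO)[C@H](Oc2cc(OCc3ccccc3)cc(OCc3ccccc3)c2)c2ccc(OCc3ccccc3)cc2)cc1 | intermediate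
24 | (2S,3S)-3-[3,5-bis(benzyloxy)phenoxy]-3-[4-(benzyloxy)phenyl]-2-[(2S,3R)-5,7-bis(benzyloxy)-2-(4-methoxyphenyl)-4-oxochroman-3-yl]propanoic acid | COc1ccc([C@H]2Oc3cc(OCc4ccccc4)cc(OCc4ccccc4)c3C(=O)[C@@H]2[C@H](C(=O)O)[C@H](Oc2cc(OCc3ccccc3)cc(OCc3ccccc3)c2)c2ccc(OCc3ccccc3)cc2)cc1 | intermediate
25 | mixed anhydride of 24 with trifluoroacetic acid | COc1ccc([C@H]2Oc3cc(OCc4ccccc4)cc(OCc4ccccc4)c3C(=O)[C@@H]2[C@H](C(=O)OC(=O)C(F)(F)F)[C@H](Oc2cc(OCc3ccccc3)cc(OCc3ccccc3)c2)c2ccc(OCc3ccccc3)cc2)cc1 | intermediate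
26 | (2S,3R,2''S,3''S)-5,5'',7,7''-tetrakis(benzyloxy)-2''-[4-(benzyloxy)phenyl]-2-(4-methoxyphenyl)-[3,3''-bichromane]-4,4''-dione | COc1ccc([C@H]2Oc3cc(OCc4ccccc4)cc(OCc4ccccc4)c3C(=O)[C@@H]2[C@@H]2C(=O)c3c(OCc4ccccc4)cc(OCc4ccccc4)cc3O[C@@H]2c2ccc(OCc3ccccc3)cc2)cc1 | intermediate
27 | (2S,3R,2''S,3''S)-5,5'',7,7''-tetrahydroxy-2''-(4-hydroxyphenyl)-2-(4-methoxyphenyl)-[3,3''-bichromane]-4,4''-dione | COc1ccc([C@H]2Oc3cc(O)cc(O)c3C(=O)[C@@H]2[C@@H]2C(=O)c3c(O)cc(O)cc3O[C@@H]2c2ccc(O)cc2)cc1 | target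

**Totals**

Total step count: 13 (step 1 makes the aryl donor 2; steps 2–13 are the main line).
Longest linear sequence: 12 steps (3 → 27, steps 2–13).

**Steps most likely to fail, with fallbacks**

Step 12. The acid formed in the ring closure may ionise the p-alkoxybenzylic C2''–O bond (epimerisation at C2'' or elimination) before the ring closes, or the arene may be trifluoroacetylated. The fallback closes the same bond through a buffered nitrilium ion instead of an acylium ion. It sets out from acid 24, which would be condensed with methylamine under base-free conditions (DMTMM, THF/MeOH) to give the N-methyl amide F1. Tf2O with 2-chloropyridine in CH2Cl2 at −78 → 0 °C should turn this secondary amide into a nitrilium ion, which ring A'' attacks at C4a'' to give the N-methyl ketimine F2. Hydrolysis in an aqueous NaOAc/AcOH buffer should then give 26, where the route is rejoined.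

Step 10. The hindered hydroxyl of 21 may couple too slowly, so that protodeboronation and oxidative self-coupling of the borate, or copper-promoted oxidation of the benzylic alcohol, take over. The fallback replaces the copper-bound aryl group by a free aryne, an electrophile far less sensitive to steric hindrance that still makes the bond at oxygen (retention). It sets out from alcohol 21 and from commercial 3,5-bis(benzyloxy)phenol. Bromination of the phenol with NBS (CH2Cl2, −78 → 0 °C) should give 3,5-bis(benzyloxy)-2-bromophenol F3. In one flask, HMDS should then give the aryl silyl ether F4, n-BuLi (THF, −78 °C) the lithium phenoxide F5 by bromine–lithium exchange and retro-Brook migration of silicon from oxygen to carbon, and Tf2O the 2-silylaryl triflate F6. KF and 18-crown-6 in THF at rt should release 3,5-bis(benzyloxy)benzyne F7 in the presence of 21, whose hydroxyl adds at the aryne carbon remote from the neighbouring benzyloxy group to give 22, where the route is rejoined.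

Step 9. Bu2BOTf and the amine may enolise the chromanone ketone and open ring C, or the neighbouring C3 centre may erode facial control. The fallback replaces syn-aldol plus retention by anti-aldol plus inversion under catalytic Lewis acid. It sets out from acid 15, which would be coupled with (R)-4-benzyl-1,3-oxazolidin-2-one through the mixed anhydride 16 to give the imide F8. The MgCl2-catalysed anti-aldol with 18 (Et3N, TMSCl, EtOAc) should give the silyl ether F9, and mild methanolysis the anti adduct F10 (C3'' S, C2'' R). Mitsunobu etherification with commercial 3,5-bis(benzyloxy)phenol (PPh3, DIAD, toluene, 0 °C) should invert C2'' and give the aryl ether imide F11. LiOOH cleavage through peroxy acid 23 should then give acid 24, where the route is rejoined.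

**Further compounds**

F1 | step 12 | (2S,3S)-3-[3,5-bis(benzyloxy)phenoxy]-3-[4-(benzyloxy)phenyl]-2-[(2S,3R)-5,7-bis(benzyloxy)-2-(4-methoxyphenyl)-4-oxochroman-3-yl]-N-methylpropanamide | COc1ccc([C@H]2Oc3cc(OCc4ccccc4)cc(OCc4ccccc4)c3C(=O)[C@@H]2[C@H](C(=O)NC)[C@H](Oc2cc(OCc3ccccc3)cc(OCc3ccccc3)c2)c2ccc(OCc3ccccc3)cc2)cc1
F2 | step 12 | N-methyl ketimine at C4'' of 26 | COc1ccc([C@H]2Oc3cc(OCc4ccccc4)cc(OCc4ccccc4)c3C(=O)[C@@H]2[C@@H]2C(=NC)c3c(OCc4ccccc4)cc(OCc4ccccc4)cc3O[C@@H]2c2ccc(OCc3ccccc3)cc2)cc1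
F3 | step 10 | 3,5-bis(benzyloxy)-2-bromophenol | Oc1cc(OCc2ccccc2)cc(OCc2ccccc2)c1Br
F4 | step 10 | [3,5-bis(benzyloxy)-2-bromophenoxy]trimethylsilane | C[Si](C)(C)Oc1cc(OCc2ccccc2)cc(OCc2ccccc2)c1Br
F5 | step 10 | lithium 3,5-bis(benzyloxy)-2-(trimethylsilyl)phenoxide | [Li+].[O-]c1cc(OCc2ccccc2)cc(OCc2ccccc2)c1[Si](C)(C)C
F6 | step 10 | 3,5-bis(benzyloxy)-2-(trimethylsilyl)phenyl trifluoromethanesulfonate | C[Si](C)(C)c1c(OS(=O)(=O)C(F)(F)F)cc(OCc2ccccc2)cc1OCc1ccccc1
F7 | step 10 | 3,5-bis(benzyloxy)benzyne (1,2-didehydro-3,5-bis(benzyloxy)benzene) | C1#CC(OCc2ccccc2)=CC(OCc2ccccc2)=C1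
F8 | step 9 | (4R)-4-benzyl-3-{[(2S,3R)-5,7-bis(benzyloxy)-2-(4-methoxyphenyl)-4-oxochroman-3-yl]acetyl}-1,3-oxazolidin-2-one | COc1ccc([C@H]2Oc3cc(OCc4ccccc4)cc(OCc4ccccc4)c3C(=O)[C@@H]2CC(=O)N2C(=O)OC[C@H]2Cc2ccccc2)cc1
F9 | step 9 | trimethylsilyl ether of F10 | COc1ccc([C@H]2Oc3cc(OCc4ccccc4)cc(OCc4ccccc4)c3C(=O)[C@@H]2[C@H](C(=O)N2C(=O)OC[C@H]2Cc2ccccc2)[C@@H](O[Si](C)(C)C)c2ccc(OCc3ccccc3)cc2)cc1
F10 | step 9 | (4R)-4-benzyl-3-{(2S,3R)-3-[4-(benzyloxy)phenyl]-2-[(2S,3R)-5,7-bis(benzyloxy)-2-(4-methoxyphenyl)-4-oxochroman-3-yl]-3-hydroxypropanoyl}-1,3-oxazolidin-2-one | COc1ccc([C@H]2Oc3cc(OCc4ccccc4)cc(OCc4ccccc4)c3C(=O)[C@@H]2[C@H](C(=O)N2C(=O)OC[C@H]2Cc2ccccc2)[C@@H](O)c2ccc(OCc3ccccc3)cc2)cc1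
F11 | step 9 | (4R)-4-benzyl-3-{(2S,3S)-3-[3,5-bis(benzyloxy)phenoxy]-3-[4-(benzyloxy)phenyl]-2-[(2S,3R)-5,7-bis(benzyloxy)-2-(4-methoxyphenyl)-4-oxochroman-3-yl]propanoyl}-1,3-oxazolidin-2-one | COc1ccc([C@H]2Oc3cc(OCc4ccccc4)cc(OCc4ccccc4)c3C(=O)[C@@H]2[C@H](C(=O)N2C(=O)OC[C@H]2Cc2ccccc2)[C@H](Oc2cc(OCc3ccccc3)cc(OCc3ccccc3)c2)c2ccc(OCc3ccccc3)cc2)cc1
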